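(Its constants stand for no real mixture; the rest is arithmetic.)

Compare two losses of target: the burst while substrate still feeds the solution, and the drip that follows from the crystals.

1. target and crystals together at 30 min, in percent of the substrate charged
2. concentration of dissolved gas in solution at 30 min, in percent of saturation

substrate 2.0 M; gas phase 200 mM (held); time 30 min

- for target the crystals are counted in
- a doubled species enters its step squared and goes two at a time
- as a solid, counted per litre of solution: crystals
- at the start none of the gas is dissolved
- run time (flask): 30 min

Start with the gas. Uptake runs at 110 min⁻¹, far faster than the charged substrate consumes dissolved gas, at 1.56 min⁻¹. So put dissolved gas at saturation, and treat the substrate as pseudo-first-order with lifetime 6.41 min. The run lasts 4.68 lifetimes. So count the charge as turned over, and let the homo dimer step carry the late draw on the gas, at 0.216 min⁻¹. That leaves the solution at: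

saturation = 99.8%

Now follow dissolved target. Its over-reaction to over-reacted product runs far slower than its loss to over-reaction product, so drop it. While fed, target divides between crystals at 0.89 min⁻¹ and over-reaction at 0.24 min⁻¹. Call the burst share the part of newly made target lost to over-reaction, 21.2%. Once the feed ends, dissolving crystals balance over-reaction, and [target] rests below 0.052 M, at 0.0410 M. Join both ends:

burst = share × charge = 0.425 M

drip = resting [target] × 0.24 min⁻¹ × time = 0.295 M

kept = 64.0% of the charge

The forecast gives 63%, against my 64.0%, and 99.8%, holding that the crystals' presence “keeps dissolved target near its solubility limit”.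

The flask gives 63.1% and 99.8%.

    gas phase ⇌ dissolved gas, rate k1*(csat - [dissolved gas]) (k1 = 110 min⁻¹, csat = 200 mM)
    substrate + dissolved gas → target (k2 = 0.78 M⁻¹ min⁻¹)
    dissolved gas + target → over-reacted product (k3 = 0.031 M⁻¹ min⁻¹)
    crystals ⇌ target, rate k4*(cs4 - [target]) while solid is left; crystals form when [target] > cs4 (cs4 = 0.052 M, k4 = 0.89 min⁻¹)
    2 dissolved gas → homo dimer (k5 = 0.54 M⁻¹ min⁻¹)
    target → over-reaction product (k6 = 0.24 min⁻¹)

Now take the neighbour flask, charged with 0.50 M of substrate, with the time and the rest held. Scale the burst with the charge, to 0.106 M. Keep the drip at 0.295 M, now larger than the burst. Then the neighbour flask should keep 19.8%. In the neighbour flask, crystals still stand at 11.7% of its charge, over-reaction product holds 77.1%, and target and crystals together hold 20.0%.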